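**Retrosynthetic overview**

1. Target 21 comes from hexaacetate 20 by global deacetylation, so no acid touches the prenyl group or the adduct.
2. 20 is the endo [4+2] adduct of dienophile 10 (morachalcone A triacetate, chelating 2'-OH free) and diene 19 (dehydroprenyl-isoliquiritigenin triacetate). This is the new step: a catalytic asymmetric Diels–Alder reaction that forms the cyclohexene and all three stereocentres.
3. 19 comes from aryl iodide 16 and dienylboronate 18 (Suzuki); 16 comes from iodoketone 3 and aldehyde 12 (Claisen–Schmidt, then MOM to acetate exchange).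
4. 10 comes from prenyl ketone 4 (Stille prenylation of 3) and aldehyde 6 (Claisen–Schmidt, MOM removal, selective acetylation).
5. Both halves share iodoketone 3, made from 2,4-dihydroxyacetophenone 1. The aromatic rings are bought; the cyclohexene is the only ring formed (step 14).

Assumption: the target is taken as the SMILES string shows it, (1S,5S,6R) at the cyclohexene (C1 aryl cis, C5 aryl trans to the C6 aroyl group); the ligand hand in step 14 and in its fallback follows a working model, is checked on the first run by chiral HPLC and CD, and the mirror-image ligand is used if the sense is reversed.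

**Route**

Step 1
Reactants: 1 2,4-dihydroxyacetophenone
Product: 2 1-(2,4-dihydroxy-3-iodophenyl)ethanone
Conditions: I2 (0.4 equiv), HIO3 (0.2 equiv), EtOH–H2O, rt
Reagents that add atoms: iodine, II; iodic acid, OI(=O)=O
Why: Electrophilic aromatic iodination goes to C3, the carbon ortho to both hydroxyl groups, and HIO3 reoxidises the iodide so that all iodine ends up in the product.

Step 2
Reactants: 2 1-(2,4-dihydroxy-3-iodophenyl)ethanone
Product: 3 1-[3-iodo-2,4-bis(methoxymethoxy)phenyl]ethanone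
Conditions: NaH (2.5 equiv), MOMCl (2.5 equiv), DMF, 0 °C to rt
Reagents that add atoms: chloromethyl methyl ether (MOMCl), COCCl
Why: Williamson-type O-alkylation of both sodium phenoxides; NaH also frees the chelated 2-OH, and the MOM acetals survive the base and palladium steps that follow.

Step 3
Reactants: 3 1-[3-iodo-2,4-bis(methoxymethoxy)phenyl]ethanone
Product: 4 1-[2,4-bis(methoxymethoxy)-3-(3-methylbut-2-en-1-yl)phenyl]ethanone
Conditions: tributyl(3-methylbut-2-en-1-yl)stannane (1.3 equiv), Pd(PPh3)4 (5 mol%), DMF, 90 °C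
Reagents that add atoms: tributyl(3-methylbut-2-en-1-yl)stannane, CCCC[Sn](CCCC)(CCCC)CC=C(C)C
Why: Stille cross-coupling; reductive elimination at the unsubstituted allyl terminus gives the linear prenyl arene, and ketone and acetals are inert.

Step 4
Reactants: 5 2,4-dihydroxybenzaldehyde
Product: 6 2,4-bis(methoxymethoxy)benzaldehyde
Conditions: NaH (2.4 equiv), MOMCl (2.4 equiv), DMF, 0 °C to rt
Reagents that add atoms: chloromethyl methyl ether (MOMCl), COCCl
Why: Williamson-type O-alkylation of both phenoxides gives a base-stable, non-enolisable aldehyde for the condensation.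

Step 5
Reactants: 4 1-[2,4-bis(methoxymethoxy)-3-(3-methylbut-2-en-1-yl)phenyl]ethanone; 6 2,4-bis(methoxymethoxy)benzaldehyde
Product: 8 (E)-1-[2,4-bis(methoxymethoxy)-3-(3-methylbut-2-en-1-yl)phenyl]-3-[2,4-bis(methoxymethoxy)phenyl]prop-2-en-1-one, via aldol adduct 7 (not isolated)
Conditions: KOH (5 equiv), EtOH–H2O, rt, 24 h
Reagents that add atoms: none
Why: Claisen–Schmidt condensation; the enolate of 4 adds to 6 and aldol 7 loses water by E1cB to the conjugated, thermodynamically favoured E-enone.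

Step 6
Reactants: 8 (E)-1-[2,4-bis(methoxymethoxy)-3-(3-methylbut-2-en-1-yl)phenyl]-3-[2,4-bis(methoxymethoxy)phenyl]prop-2-en-1-one
Product: 9 morachalcone A, (E)-1-[2,4-dihydroxy-3-(3-methylbut-2-en-1-yl)phenyl]-3-(2,4-dihydroxyphenyl)prop-2-en-1-one
Conditions: HCl (3 M aq.), MeOH, 50 °C, 45 min, dark
Reagents that add atoms: none
Why: Acid-catalysed transacetalisation of the four MOM ethers to methanol; short heating in the dark limits prenyl cyclisation and E/Z isomerisation of the enone.

Step 7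
Reactants: 9 morachalcone A
Product: 10 (E)-1-[4-acetoxy-2-hydroxy-3-(3-methylbut-2-en-1-yl)phenyl]-3-(2,4-diacetoxyphenyl)prop-2-en-1-one
Conditions: Ac2O (3.3 equiv), pyridine, CH2Cl2, 0 °C
Reagents that add atoms: acetic anhydride, CC(=O)OC(C)=O
Why: Chemoselective O-acetylation of the three unchelated phenols; the 2'-OH, hydrogen-bonded to the ketone and flanked by the prenyl group, stays free as the later binding site.

Step 8
Reactants: 11 4-hydroxybenzaldehyde
Product: 12 4-(methoxymethoxy)benzaldehyde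
Conditions: NaH (1.2 equiv), MOMCl (1.2 equiv), DMF, 0 °C to rt
Reagents that add atoms: chloromethyl methyl ether (MOMCl), COCCl
Why: Williamson-type O-alkylation of the phenoxide gives a base-stable aldehyde partner.

Step 9
Reactants: 3 1-[3-iodo-2,4-bis(methoxymethoxy)phenyl]ethanone; 12 4-(methoxymethoxy)benzaldehyde
Product: 14 (E)-1-[3-iodo-2,4-bis(methoxymethoxy)phenyl]-3-[4-(methoxymethoxy)phenyl]prop-2-en-1-one, via aldol adduct 13 (not isolated)
Conditions: KOH (5 equiv), EtOH–H2O, rt, 24 h
Reagents that add atoms: none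
Why: Claisen–Schmidt condensation with E1cB loss of water from aldol 13 to the E-enone; the aryl iodide is inert to hydroxide.

Step 10
Reactants: 14 (E)-1-[3-iodo-2,4-bis(methoxymethoxy)phenyl]-3-[4-(methoxymethoxy)phenyl]prop-2-en-1-one
Product: 15 (E)-1-(2,4-dihydroxy-3-iodophenyl)-3-(4-hydroxyphenyl)prop-2-en-1-one
Conditions: HCl (3 M aq.), MeOH, 50 °C
Reagents that add atoms: none
Why: Acid-catalysed MOM cleavage, done before the acid-sensitive diene is installed.

Step 11
Reactants: 15 (E)-1-(2,4-dihydroxy-3-iodophenyl)-3-(4-hydroxyphenyl)prop-2-en-1-one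
Product: 16 (E)-1-(2,4-diacetoxy-3-iodophenyl)-3-(4-acetoxyphenyl)prop-2-en-1-one
Conditions: Ac2O (5 equiv), Et3N, DMAP (10 mol%), CH2Cl2, 0 °C to rt
Reagents that add atoms: acetic anhydride, CC(=O)OC(C)=O
Why: DMAP-catalysed exhaustive acetylation also caps the chelated 2'-OH, so this chalcone cannot bind the chiral Lewis acid in step 14.

Step 12
Reactants: 17 2-methylbut-1-en-3-yne
Product: 18 (E)-4,4,5,5-tetramethyl-2-(3-methylbuta-1,3-dien-1-yl)-1,3,2-dioxaborolane
Conditions: pinacolborane (1.0 equiv), Cp2Zr(H)Cl (5 mol%), Et3N (10 mol%), CH2Cl2, rt, sealed tube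
Reagents that add atoms: pinacolborane, CC1(C)OBOC1(C)C
Why: Zirconium-catalysed hydroboration of the terminal alkyne is syn and anti-Markovnikov, giving the E-dienylboronate and leaving the 1,1-disubstituted alkene alone.

Step 13
Reactants: 16 (E)-1-(2,4-diacetoxy-3-iodophenyl)-3-(4-acetoxyphenyl)prop-2-en-1-one; 18 (E)-4,4,5,5-tetramethyl-2-(3-methylbuta-1,3-dien-1-yl)-1,3,2-dioxaborolane
Product: 19 (E)-1-{2,4-diacetoxy-3-[(E)-3-methylbuta-1,3-dien-1-yl]phenyl}-3-(4-acetoxyphenyl)prop-2-en-1-one
Conditions: Pd(OAc)2 (5 mol%), SPhos (10 mol%), CsF (3 equiv), 1,4-dioxane, 60 °C, dark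
Reagents that add atoms: none
Why: Suzuki–Miyaura coupling with retention of the E-alkenyl geometry; SPhos handles the doubly ortho-substituted iodide and anhydrous fluoride activation spares the aryl acetates.

Step 14
Reactants: 10 (E)-1-[4-acetoxy-2-hydroxy-3-(3-methylbut-2-en-1-yl)phenyl]-3-(2,4-diacetoxyphenyl)prop-2-en-1-one; 19 (E)-1-{2,4-diacetoxy-3-[(E)-3-methylbuta-1,3-dien-1-yl]phenyl}-3-(4-acetoxyphenyl)prop-2-en-1-one (1.5 equiv)
Product: 20 (E)-1-{2,4-diacetoxy-3-[(1S,5S,6R)-6-[4-acetoxy-2-hydroxy-3-(3-methylbut-2-en-1-yl)benzoyl]-5-(2,4-diacetoxyphenyl)-3-methylcyclohex-2-en-1-yl]phenyl}-3-(4-acetoxyphenyl)prop-2-en-1-one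
Conditions: [Cu((R,R)-t-Bu-box)](SbF6)2 (10 mol%; (R,R)-t-Bu-box = 2,2'-(propane-2,2-diyl)bis[(4R)-4-tert-butyl-4,5-dihydro-1,3-oxazole]), 2,6-di-tert-butyl-4-methylpyridine (10 mol%), 4 Å MS, CH2Cl2, −20 °C to rt, dark
Reagents that add atoms: none
Why: Proposed new method: a catalytic endo- and enantioselective Diels–Alder reaction of a 2'-hydroxychalcone under two-point binding to a chiral bis(oxazoline) complex of divalent copper; the phenol oxygen (deprotonated through the hindered pyridine) and the ketone oxygen of 10 chelate the square-planar copper centre in a six-membered ring with the same topology as a bound N-enoyl oxazolidinone, which lowers the LUMO of the s-cis enone, holds the phenoxide away from the β-carbon (no flavanone) and lets one tert-butyl group of the (R,R)-ligand cover the α-Re face, so diene 19 adds its CH2 terminus to the β-carbon and its aryl-bearing terminus to the α-carbon from the α-Si face through the endo transition state (diene C2/C3 under the copper-bound carbonyl, the bulky diacetoxyaryl group turned away from the metal), which sets 6R and, because addition is suprafacial on the E-enone and the E-diene, 5S (aryl trans to aroyl) and 1S (aryl cis to aroyl); 19 has no free chelating hydroxyl, so its own enone stays unactivated, and proton exchange between fresh 10 and the copper-bound product phenoxide turns the catalyst over; closest known reaction types: bis(oxazoline)–copper catalysed Diels–Alder reactions of chelating N-enoyl imides, and the stoichiometric chiral borate-promoted Diels–Alder reaction of 2'-hydroxychalcones.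

Step 15
Reactants: 20 (E)-1-{2,4-diacetoxy-3-[(1S,5S,6R)-6-[4-acetoxy-2-hydroxy-3-(3-methylbut-2-en-1-yl)benzoyl]-5-(2,4-diacetoxyphenyl)-3-methylcyclohex-2-en-1-yl]phenyl}-3-(4-acetoxyphenyl)prop-2-en-1-one
Product: 21 (E)-1-{2,4-dihydroxy-3-[(1S,5S,6R)-6-[2,4-dihydroxy-3-(3-methylbut-2-en-1-yl)benzoyl]-5-(2,4-dihydroxyphenyl)-3-methylcyclohex-2-en-1-yl]phenyl}-3-(4-hydroxyphenyl)prop-2-en-1-one (CNP0283121.1)
Conditions: K2CO3 (0.5 equiv), degassed MeOH–THF, 0 °C to rt, argon, dark; then pH 5 buffer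
Reagents that add atoms: none
Why: Base-catalysed transesterification of the six aryl acetates to methanol is mild enough to leave the prenyl group, both enone units and the three stereocentres (including C6 next to the ketone) untouched.

**Compound list**

1 | 2,4-dihydroxyacetophenone | CC(=O)c1ccc(O)cc1O | starting material
2 | 1-(2,4-dihydroxy-3-iodophenyl)ethanone | CC(=O)c1ccc(O)c(I)c1O | intermediate
3 | 1-[3-iodo-2,4-bis(methoxymethoxy)phenyl]ethanone | CC(=O)c1ccc(OCOC)c(I)c1OCOC | intermediate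
4 | 1-[2,4-bis(methoxymethoxy)-3-(3-methylbut-2-en-1-yl)phenyl]ethanone | CC(=O)c1ccc(OCOC)c(CC=C(C)C)c1OCOC | intermediate
5 | 2,4-dihydroxybenzaldehyde | O=Cc1ccc(O)cc1O | starting material
6 | 2,4-bis(methoxymethoxy)benzaldehyde | O=Cc1ccc(OCOC)cc1OCOC | intermediate
7 | aldol adduct (racemic, not isolated), 1-[2,4-bis(methoxymethoxy)-3-(3-methylbut-2-en-1-yl)phenyl]-3-[2,4-bis(methoxymethoxy)phenyl]-3-hydroxypropan-1-one | COCOc1ccc(C(=O)CC(O)c2ccc(OCOC)cc2OCOC)c(OCOC)c1CC=C(C)C | intermediate
8 | (E)-1-[2,4-bis(methoxymethoxy)-3-(3-methylbut-2-en-1-yl)phenyl]-3-[2,4-bis(methoxymethoxy)phenyl]prop-2-en-1-one | COCOc1ccc(C(=O)/C=C/c2ccc(OCOC)cc2OCOC)c(OCOC)c1CC=C(C)C | intermediate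
9 | morachalcone A, (E)-1-[2,4-dihydroxy-3-(3-methylbut-2-en-1-yl)phenyl]-3-(2,4-dihydroxyphenyl)prop-2-en-1-one | CC(C)=CCc1c(O)ccc(C(=O)/C=C/c2ccc(O)cc2O)c1O | intermediate
10 | (E)-1-[4-acetoxy-2-hydroxy-3-(3-methylbut-2-en-1-yl)phenyl]-3-(2,4-diacetoxyphenyl)prop-2-en-1-one | CC(C)=CCc1c(OC(C)=O)ccc(C(=O)/C=C/c2ccc(OC(C)=O)cc2OC(C)=O)c1O | intermediate
11 | 4-hydroxybenzaldehyde | O=Cc1ccc(O)cc1 | starting material
12 | 4-(methoxymethoxy)benzaldehyde | O=Cc1ccc(OCOC)cc1 | intermediate
13 | aldol adduct (racemic, not isolated), 3-hydroxy-1-[3-iodo-2,4-bis(methoxymethoxy)phenyl]-3-[4-(methoxymethoxy)phenyl]propan-1-one | COCOc1ccc(C(O)CC(=O)c2ccc(OCOC)c(I)c2OCOC)cc1 | intermediate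
14 | (E)-1-[3-iodo-2,4-bis(methoxymethoxy)phenyl]-3-[4-(methoxymethoxy)phenyl]prop-2-en-1-one | COCOc1ccc(/C=C/C(=O)c2ccc(OCOC)c(I)c2OCOC)cc1 | intermediate
15 | (E)-1-(2,4-dihydroxy-3-iodophenyl)-3-(4-hydroxyphenyl)prop-2-en-1-one | Oc1ccc(/C=C/C(=O)c2ccc(O)c(I)c2O)cc1 | intermediate
16 | (E)-1-(2,4-diacetoxy-3-iodophenyl)-3-(4-acetoxyphenyl)prop-2-en-1-one | CC(=O)Oc1ccc(/C=C/C(=O)c2ccc(OC(C)=O)c(I)c2OC(C)=O)cc1 | intermediate
17 | 2-methylbut-1-en-3-yne | C=C(C)C#C | starting material
18 | (E)-4,4,5,5-tetramethyl-2-(3-methylbuta-1,3-dien-1-yl)-1,3,2-dioxaborolane | C=C(C)/C=C/B1OC(C)(C)C(C)(C)O1 | intermediate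
19 | (E)-1-{2,4-diacetoxy-3-[(E)-3-methylbuta-1,3-dien-1-yl]phenyl}-3-(4-acetoxyphenyl)prop-2-en-1-one | CC(=O)Oc1ccc(/C=C/C(=O)c2ccc(OC(C)=O)c(/C=C/C(C)=C)c2OC(C)=O)cc1 | intermediate
20 | (E)-1-{2,4-diacetoxy-3-[(1S,5S,6R)-6-[4-acetoxy-2-hydroxy-3-(3-methylbut-2-en-1-yl)benzoyl]-5-(2,4-diacetoxyphenyl)-3-methylcyclohex-2-en-1-yl]phenyl}-3-(4-acetoxyphenyl)prop-2-en-1-one | CC(C)=CCc1c(OC(C)=O)ccc(C(=O)[C@H]2[C@@H](c3c(OC(C)=O)ccc(C(=O)/C=C/c4ccc(OC(C)=O)cc4)c3OC(C)=O)C=C(C)C[C@@H]2c2ccc(OC(C)=O)cc2OC(C)=O)c1O | intermediate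
21 | (E)-1-{2,4-dihydroxy-3-[(1S,5S,6R)-6-[2,4-dihydroxy-3-(3-methylbut-2-en-1-yl)benzoyl]-5-(2,4-dihydroxyphenyl)-3-methylcyclohex-2-en-1-yl]phenyl}-3-(4-hydroxyphenyl)prop-2-en-1-one | CC(C)=CCc1c(O)ccc(C(=O)[C@H]2[C@@H](c3c(O)ccc(C(=O)/C=C/c4ccc(O)cc4)c3O)C=C(C)C[C@@H]2c2ccc(O)cc2O)c1O | target

**Step count and risks**

Total steps: 15. Longest linear sequence: 8 steps (steps 1, 2, 3, 5, 6, 7, 14, 15; the diene arm through steps 1, 2, 9, 10, 11, 13, 14, 15 is also 8).

Most likely to fail, 1: step 14 (the proposed new cycloaddition). The β-aryl enone may be too weakly activated, the product may hold on to the copper centre, the endo/exo ratio is untested, and traces of strong acid could destroy the diene or close the prenyl group onto the free phenol. The exo isomer, if formed, is removed by chromatography. The fallback uses known chemistry, sets out from 10 and 19 and comes back at 20. Dienophile 10 is stirred in THF with (R)-VANOL (3,3'-diphenyl-2,2'-bi-1-naphthol, 1.2 equiv), BH3·THF and AcOH, with loss of hydrogen, which gives the VANOL borate chelate of 10 F1. The solvent is changed to PhCF3, 19 is added, and the cycloaddition at rt leaves the adduct on boron as the VANOL borate chelate of 20 F2. Aqueous work-up hydrolyses F2 and returns the ligand, and the endo adduct 20 is separated from the exo isomer on silica. This stoichiometric chiral borate-promoted Diels–Alder reaction of 2'-hydroxychalcones with acetylated aryl dienes is established for this family of adducts.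

Most likely to fail, 2: step 13 (Suzuki coupling). The iodide is flanked by two acetoxy groups, fluoride may cleave aryl acetates, and the product diene can polymerise. The fallback sets out from 16 and comes back at 19. A Heck reaction of 16 with 2-methylbut-3-en-2-ol (Pd(OAc)2, n-Bu4NCl, NaHCO3, DMF, 70 °C) gives the tertiary allylic alcohol (E)-1-{2,4-diacetoxy-3-[(E)-3-hydroxy-3-methylbut-1-en-1-yl]phenyl}-3-(4-acetoxyphenyl)prop-2-en-1-one F3. Dehydration with catalytic PPTS in toluene at 70 °C over 4 Å MS, through the aryl-stabilised allyl cation, then gives diene 19.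

Most likely to fail, 3: step 3 (Stille prenylation). Transmetalation at the doubly ortho-substituted iodide may be slow, with protodeiodination and some reverse-prenyl isomer. The fallback sets out from 1 and comes back at 4. Direct C-prenylation of 1 with prenyl bromide in aqueous KOH (0 °C to rt) gives 1-[2,4-dihydroxy-3-(3-methylbut-2-en-1-yl)phenyl]ethanone F4 in modest yield after the 5-prenyl isomer and O-prenyl ethers are removed on silica. NaH and MOMCl in DMF then convert F4 into 4. Iodoketone 3 is still made for the diene arm.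

**Further compounds**

F1 | step 14 | VANOL borate chelate of 10 (spiro borate on the 2'-oxygen and ketone oxygen of 10; (R) axis of the ligand as named, not encoded in the string) | CC(C)=CCc1c(OC(C)=O)ccc2c1O[B-]1(Oc3c(-c4c(O1)c5ccccc5cc4-c4ccccc4)c(-c4ccccc4)cc4ccccc34)[O+]=C2/C=C/c1ccc(OC(C)=O)cc1OC(C)=O
F2 | step 14 | VANOL borate chelate of 20 (same spiro borate on the cycloadduct; (R) axis of the ligand as named, not encoded in the string) | CC(C)=CCc1c(OC(C)=O)ccc2c1O[B-]1(Oc3c(-c4c(O1)c5ccccc5cc4-c4ccccc4)c(-c4ccccc4)cc4ccccc34)[O+]=C2[C@H]6[C@@H](c7c(OC(C)=O)ccc(C(=O)/C=C/c8ccc(OC(C)=O)cc8)c7OC(C)=O)C=C(C)C[C@@H]6c6ccc(OC(C)=O)cc6OC(C)=O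
F3 | step 13 | (E)-1-{2,4-diacetoxy-3-[(E)-3-hydroxy-3-methylbut-1-en-1-yl]phenyl}-3-(4-acetoxyphenyl)prop-2-en-1-one | CC(=O)Oc1ccc(/C=C/C(=O)c2ccc(OC(C)=O)c(/C=C/C(C)(C)O)c2OC(C)=O)cc1
F4 | step 3 | 1-[2,4-dihydroxy-3-(3-methylbut-2-en-1-yl)phenyl]ethanone | CC(=O)c1ccc(O)c(CC=C(C)C)c1O
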